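If the rate of a flask follows its catalyst, catalyst charged times time should set how far it has gone, so read every flask on north-west's clock.

all flasks: substrate 2.0 × 10⁻⁴ M
- south: free catalyst 12 µM; added ligand 28 µM; run made earlier
- north-east: free catalyst 12 µM; added ligand 59 µM; run made earlier
- north-west: free catalyst 24 µM; added ligand 38 µM; run made earlier
- summer: free catalyst 25 µM; added ligand 25 µM; time 6.0 min
- autumn: free catalyst 12 µM; added ligand 38 µM; time 6.0 min

| run | time / min | product / % | substrate / % |
|---|---|---|---|
| south | 0.200 | 3.0 | 93.4 |
| south | 0.667 | 11.2 | 85.4 |
| south | 1.00 | 16.0 | 79.7 |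
| south | 1.50 | 22.9 | 73.0 |
| south | 2.50 | 38.3 | 58.4 |
| south | 3.00 | 45.6 | 51.2 |
| north-east | 0.250 | 3.3 | 92.5 |
| north-east | 0.417 | 6.0 | 90.4 |
| north-east | 0.667 | 9.3 | 86.6 |
| north-east | 1.00 | 14.0 | 82.1 |
| north-east | 2.00 | 28.5 | 69.1 |
| north-east | 3.00 | 40.8 | 56.1 |
| north-west | 0.250 | 7.0 | 85.2 |
| north-west | 0.833 | 25.1 | 67.9 |
| north-west | 1.33 | 38.4 | 54.6 |
| north-west | 2.00 | 55.4 | 40.0 |
| north-west | 3.00 | 74.3 | 21.9 |

(scatter of a reading: 0.5 percentage points)

- the numbers in the tables scatter by 0.5 percentage points (one standard deviation)
- a reading or a percentage of product counts all its forms, free or not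

1. which of the two ends with the higher amount of product, in percent of the substrate charged ("neither" if they lie within 2 percentage points) (summer / autumn / neither)
2. product at the end, in percent of the substrate charged, summer
3. product at the end, in percent of the substrate charged, autumn

Autumn's exposure, its free catalyst charged times its time over the same product at north-west's last reading, is 1.00. This is the zero of the scale: at that exposure, and with north-west's ligand, autumn should repeat the reading of 74.3 % product. Test the number on south and north-east, both at exposure 0.500. Their 45.6 % and 40.8 % lie between north-west's 38.4 % and 55.4 %, which bracket that exposure, but about twice the ligand costs 4.8 percentage points, so exposure is not the whole story. Summer's exposure is 2.08, which runs 3.25 min past north-west's last reading on that clock. Continue north-west's last fall of substrate, 40.0 % to 21.9 %, as a pseudo-first-order tail, and my reckoning leaves 3.09 % substrate, so about 96.9 % product.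

The forecast named summer, with 92 % for summer (range 72 % to 98 %) and 75 % for autumn (range 69 % to 81 %). For summer it stands below my figure, and of that number it says: “I shade it down and widen the range”.

    substrate + free catalyst ⇌ catalyst intermediate A (K = 12000 M⁻¹, k = 18000 M⁻¹ s⁻¹)
    catalyst intermediate A ⇌ catalyst intermediate B (K = 0.430, k = 1.30 s⁻¹)
    catalyst intermediate B → free catalyst + product (k = 0.240 s⁻¹)
    free catalyst + added ligand ⇌ idle complex (K = 16000 M⁻¹, k = 43000 M⁻¹ s⁻¹)
    crystals ⇌ product, rate k5*(cs5 - [product]) while solid is left; crystals form when [product] > cs5 (solubility = 0.00230 mM, k = 0.750 s⁻¹)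

Read the result: summer gives 98.4 % and autumn 74.8 %, so summer ends higher, and 6.4 points above the forecast. Now take the neighbour of autumn charged with 3.0 × 10⁻⁶ M of free catalyst, other charges and time held. Its exposure is 0.250, or 0.750 min on north-west's clock, just short of the reading of 25.1 % at 0.833 min. Scaling that reading in proportion gives 22.6 % product. The neighbour gives 23.3 % at 6.0 min, with 75.8 % of the substrate still unbound.

The runs were generated by integration with constants of no real substance; noise was put on by code.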